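The trap in a run like these is to count every L that disappears as monomer in chains.

| flask | L | Z | E | remark | time |
|---|---|---|---|---|---|
| oak | 0.20 M (fed, over 15 h) | 0.28 M | 2 mM | run made earlier; the fed solution adds 1.0 times the starting volume |  |
| elm | 0.20 M (fed, over 15 h) | 0.44 M | 2 mM | run made earlier; the fed solution adds 1.0 times the starting volume |  |
| alder | 0.10 M (fed, over 15 h) | 0.20 M | 2 mM | run made earlier; the fed solution adds 1.0 times the starting volume |  |
| flask | 0.20 M (fed, over 15 h) | 0.200 M | 2.0 mM | the fed solution adds 1.0 times the starting volume | 10 d |

- oak (time / d: Q / %, L / %): 0.833: 16.7, 67.0; 2.00: 17.3, 44.8; 4.00: 16.8, 25.9; 6.00: 16.9, 16.3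
- elm (time / d: Q / %, L / %): 0.500: 12.8, 54.6; 1.04: 16.5, 52.3; 2.50: 16.5, 24.1; 6.00: 16.7, 5.0
- alder (time / d: Q / %, L / %): 1.67: 18.6, 54.7; 3.00: 18.7, 38.6; 5.00: 18.9, 25.2; 6.00: 18.8, 20.5

(readings scatter by 0.3 percentage points)

- every charge counts on the volume at the start, and the solution that is fed holds the whole dose
- the average divides the monomer in chains by the number of chains, living and dead together; two radicals that join make one chain
- the earlier runs were read with a standard deviation of 0.3 percentage points
- the earlier runs do not show the number of chains; that part of a forecast is a guess
- percentages count the whole charge, also what has not yet gone in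

1. average number of monomer units in a chain (living and dead chains, two that joined counted as one) at 10 d
2. part of the L that has reacted at 10 d

Where did the L go? In the oak run Q stayed near 16.9% from 0.833 d on, while L fell from 67.0% to 16.3% at 6.00 d. The elm run, with its richer Z charge and the same charges of L and E, held less L at that time, so I tried the simplest case, L and Z reacting one to one.

How fast? If they do, the gap cZ − cL stays fixed once the feed is over and Q has stopped growing, and ln(cZ/cL) climbs in a straight line. In the final volume the oak gap was 0.0569 M. Between 2.00 d and 6.00 d the readings gave k, the loss rate of L divided by cL times cZ, a second-order rate constant: 3.00 L mol⁻¹ d⁻¹.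

What remained in the flask at 10 d? Its charges of Z and L are equal, the symmetric case, so the gap is just what Q took. With the oak Q, from the same charges of L and E but more Z, that gap in the final volume came to 0.0169 M. I counted the whole charge as present from the start, with Q already taken off, and reached cZ/cL = 2.00. By this estimate L stood at 16.9% of the charge, so I expected c of 83.1%.

The chain count was a guess: I supposed that each E gave two radicals that joined in pairs, which meant one chain per E and a dp of 16.9.

The forecast, higher than mine on dp, gave dp 22 (14 to 36) and c 82.7% (81.5% to 83.8%), holding that “L must be lost to a 1:1 side reaction with Z”.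

The flask gave dp 17.5 and c 83.1%.

    E → 2 D (k = 0.00668 min⁻¹)
    L + D → X + Q (k = 1.32 × 10⁵ L mol⁻¹ min⁻¹)
    2 X → J (k = 2.60 × 10⁶ L mol⁻¹ s⁻¹)
    Z + L → G (k = 0.00211 L mol⁻¹ min⁻¹)
    L + X → Q + X, rate k5*[X]*[L] (k = 9090 L mol⁻¹ min⁻¹)

At 2.31 d the half-life of L in the flask was 3.4 d by the reaction with Z, shorter than the 7400 d by the reaction of L to Q. That second half-life was long against 10 d, and Q stood at 17.5% at 5.00 d and 17.5% at 10.0 d. With k and the flask's own Q, my reckoning gave L 16.7% of the charge, and the flask held 16.9%. For a second flask, the same but with 0.080 M of L, where Q stood at 19.5% of its charge, the same reckoning gave L 7.47% of that charge, and that flask held 7.67%.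

(Readings and results stem from a simulated flask for an exercise.)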